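The plan rests on closing the ten-membered carbocycle (C1–C10, germacranolide numbering) last, at its only olefin. Ring-closing metathesis joins a vinyl group on the lactone carbon C6 to an isopropenyl group on the benzoyloxy carbon C3 and creates the Z-trisubstituted C4=C5 bond; the step exploits that this olefin, flanked by the C3 and C6 oxygens, is the less strained Z isomer inside the ring. The precursor is a fully dressed seco-diene that already holds the α-methylene-γ-lactone, the C1–C10 epoxide, both esters and all eight stereocentres, so the key step gives the target itself. It is assembled by chromium-mediated allylation (C7–C8), Mitsunobu esterification with inversion at C8 and Shi epoxidation.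

Key step: step 17

Remark on the chemistry: germacranolide numbering is used. C1 and C10 are the epoxide carbons (methyl on C10), C3 bears the benzoate, C4=C5 is the ring olefin (methyl on C4), C6 bears the lactone oxygen, C7 is the fusion carbon, C8 bears the epoxy ester, and C11, C12, C13 are the lactone α-carbon, carbonyl carbon and exocyclic methylene. It is assumed that the closed transition state of step 14 gives the 8S (anti) carbinol, which is why the ester is put on with inversion in step 15.

Step 1
Reactants: 1 (S)-5-(hydroxymethyl)dihydrofuran-2(3H)-one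
Product: 2 (S)-5-oxotetrahydrofuran-2-carbaldehyde
Conditions: Dess–Martin periodinane, CH2Cl2, 0 °C to rt
Reagents that add atoms: none
Why: Dess–Martin oxidation of the primary alcohol under neutral conditions leaves the oxygen-bearing stereocentre (the later C6) untouched.

Step 2
Reactants: 2 (S)-5-oxotetrahydrofuran-2-carbaldehyde
Product: 3 (S)-5-ethenyldihydrofuran-2(3H)-one
Conditions: Ph3PCH3Br, KN(SiMe3)2, THF, −78 to 0 °C
Reagents that add atoms: methyltriphenylphosphonium bromide, C[P+](c1ccccc1)(c1ccccc1)c1ccccc1.[Br-]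
Why: Wittig methylenation at low temperature is faster at the aldehyde than at the lactone carbonyl and does not touch the adjacent stereocentre.

Step 3
Reactants: 3 (S)-5-ethenyldihydrofuran-2(3H)-one
Product: 4 (5S)-5-ethenyl-3-(phenylselanyl)dihydrofuran-2(3H)-one (both C3 epimers)
Conditions: LiN(iPr)2, THF, −78 °C; then PhSeCl
Reagents that add atoms: phenylselenenyl chloride, Cl[Se]c1ccccc1
Why: α-Selenenylation of the lithium lactone enolate; the new C3 centre disappears again in step 4, so its configuration does not matter.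

Step 4
Reactants: 4 (5S)-5-ethenyl-3-(phenylselanyl)dihydrofuran-2(3H)-one
Product: 6 (R)-5-ethenyl-3-(hydroxymethyl)furan-2(5H)-one, via selenide aldol adduct 5 (not isolated)
Conditions: LiN(iPr)2, THF, −78 °C; CH2O (gas); AcOH; then 30% H2O2, 0 °C
Reagents that add atoms: formaldehyde, C=O
Why: Aldol addition of the selenium-stabilised enolate to formaldehyde, then oxidation and selenoxide syn-elimination, which runs into the ring and not toward the carbinol carbon and so gives the butenolide; no base is present, so the doubly allylic C6–H is not removed.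

Step 5
Reactants: 6 (R)-5-ethenyl-3-(hydroxymethyl)furan-2(5H)-one
Product: 7 (R)-3-(bromomethyl)-5-ethenylfuran-2(5H)-one
Conditions: CBr4, PPh3, CH2Cl2, 0 °C
Reagents that add atoms: carbon tetrabromide, BrC(Br)(Br)Br
Why: Appel bromination of the primary allylic alcohol under neutral conditions (SN2 at the CH2 group, no allylic shift).

Step 6
Reactants: 8 tert-butyl(but-3-yn-1-yloxy)dimethylsilane
Product: 10 (E)-6-[(tert-butyldimethylsilyl)oxy]-4-methylhex-3-en-1-ol, via alkenylalane 9 (not isolated)
Conditions: AlMe3, (C5H5)2ZrCl2 (cat.), CH2Cl2, rt; then n-BuLi, THF, −78 °C; ethylene oxide, −78 °C to rt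
Reagents that add atoms: trimethylaluminium, C[Al](C)C; ethylene oxide, C1CO1
Why: Zirconium-catalysed syn-methylalumination of the terminal alkyne (Negishi carboalumination) places methyl and aluminium cis, and the derived alanate opens ethylene oxide with retention, which fixes the E trisubstituted olefin (the later C1=C10).

Step 7
Reactants: 10 (E)-6-[(tert-butyldimethylsilyl)oxy]-4-methylhex-3-en-1-ol
Product: 11 (E)-6-[(tert-butyldimethylsilyl)oxy]-4-methylhex-3-enal
Conditions: Dess–Martin periodinane, NaHCO3, CH2Cl2, 0 °C; used crude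
Reagents that add atoms: none
Why: Buffered Dess–Martin oxidation should give the β,γ-unsaturated aldehyde without migration of the double bond into conjugation.

Step 8
Reactants: 11 (E)-6-[(tert-butyldimethylsilyl)oxy]-4-methylhex-3-enal
Product: 12 (3S,5E)-8-[(tert-butyldimethylsilyl)oxy]-2,6-dimethylocta-1,5-dien-3-ol
Conditions: 2-bromopropene, CrCl2, NiCl2 (cat.), chiral oxazoline–sulfonamide ligand, Et3N, THF, rt
Reagents that add atoms: 2-bromopropene, CC(Br)=C
Why: Asymmetric Nozaki–Hiyama–Kishi alkenylation, in which the 2-propenylchromium species bound to the chiral ligand adds to one aldehyde face; the ligand enantiomer is the one that delivers the 3S carbinol, and the neutral conditions spare the labile aldehyde.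

Step 9
Reactants: 12 (3S,5E)-8-[(tert-butyldimethylsilyl)oxy]-2,6-dimethylocta-1,5-dien-3-ol
Product: 13 (3S,5E)-8-[(tert-butyldimethylsilyl)oxy]-2,6-dimethylocta-1,5-dien-3-yl benzoate
Conditions: BzCl, pyridine, DMAP (cat.), CH2Cl2, 0 °C to rt
Reagents that add atoms: benzoyl chloride, O=C(Cl)c1ccccc1
Why: Acylation of the secondary allylic alcohol at oxygen, with retention at C3.

Step 10
Reactants: 13 (3S,5E)-8-[(tert-butyldimethylsilyl)oxy]-2,6-dimethylocta-1,5-dien-3-yl benzoate
Product: 14 (3S,5E)-8-hydroxy-2,6-dimethylocta-1,5-dien-3-yl benzoate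
Conditions: HF·pyridine, pyridine, THF, 0 °C
Reagents that add atoms: none
Why: Fluoride cleavage of the primary silyl ether; the allylic benzoate is stable to buffered HF.

Step 11
Reactants: 14 (3S,5E)-8-hydroxy-2,6-dimethylocta-1,5-dien-3-yl benzoate
Product: 15 (3S,5E)-2,6-dimethyl-8-oxoocta-1,5-dien-3-yl benzoate
Conditions: Dess–Martin periodinane, NaHCO3, CH2Cl2, 0 °C; used crude
Reagents that add atoms: none
Why: Buffered Dess–Martin oxidation to the β,γ-unsaturated aldehyde, taken on at once to avoid double-bond migration.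

Step 12
Reactants: 16 (E)-2-methylbut-2-en-1-ol
Product: 17 [(2R,3R)-2,3-dimethyloxiran-2-yl]methanol
Conditions: Ti(OiPr)4 (cat.), D-(−)-diethyl tartrate (cat.), t-BuOOH, 4 Å molecular sieves, CH2Cl2, −20 °C
Reagents that add atoms: tert-butyl hydroperoxide, CC(C)(C)OO
Why: Sharpless asymmetric epoxidation; with the D-(−)-tartrate the oxygen is delivered to the face that gives the (2R,3R) epoxy alcohol, so both centres are set by the catalyst.

Step 13
Reactants: 17 [(2R,3R)-2,3-dimethyloxiran-2-yl]methanol
Product: 18 (2S,3R)-2,3-dimethyloxirane-2-carboxylic acid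
Conditions: RuCl3 (cat.), NaIO4, CCl4/MeCN/H2O, rt
Reagents that add atoms: sodium periodate, [Na+].[O-]I(=O)(=O)=O
Why: Ruthenium tetroxide oxidation of the primary alcohol to the acid leaves the epoxide untouched; C2 becomes 2S only because the substituent priorities change.

Step 14
Reactants: 7 (R)-3-(bromomethyl)-5-ethenylfuran-2(5H)-one; 15 (3S,5E)-2,6-dimethyl-8-oxoocta-1,5-dien-3-yl benzoate
Product: 20 (3S,5E,8S)-8-[(2R,3R)-2-ethenyl-4-methylidene-5-oxooxolan-3-yl]-8-hydroxy-2,6-dimethylocta-1,5-dien-3-yl benzoate, via allylchromium reagent 19 (not isolated)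
Conditions: CrCl2, THF, 0 °C to rt; aqueous work-up
Reagents that add atoms: none
Why: Nozaki–Hiyama (Barbier-type) allylation in which 19 reacts at its γ-carbon C7 through a closed Zimmerman–Traxler chair: attack anti to the C6 vinyl group should give the trans lactone (7R), the equatorial aldehyde residue on the ring-locked allyl unit should give the anti carbinol (8S), and the allyl shift unveils the α-methylene lactone.

Step 15
Reactants: 20 the 8S alcohol of step 14; 18 (2S,3R)-2,3-dimethyloxirane-2-carboxylic acid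
Product: 21 (3S,5E,8R)-8-{[(2S,3R)-2,3-dimethyloxirane-2-carbonyl]oxy}-8-[(2R,3R)-2-ethenyl-4-methylidene-5-oxooxolan-3-yl]-2,6-dimethylocta-1,5-dien-3-yl benzoate
Conditions: PPh3, DIAD (betaine preformed), toluene, 0 °C to rt
Reagents that add atoms: none
Why: Mitsunobu esterification, an SN2 displacement of the oxyphosphonium ion by the carboxylate, inverts C8 from S to R; preforming the betaine keeps free phosphine away from the methylene lactone.

Step 16
Reactants: 21 the triene diester of step 15
Product: 22 the (1R,10R)-epoxide of 21, in which the E olefin C5=C6 of the octadienyl chain (C1=C10 in germacranolide numbering) has become the trans epoxide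
Conditions: D-fructose-derived Shi ketone (30 mol %), Oxone, K2CO3, Bu4NHSO4, MeCN/dimethoxymethane/aqueous buffer (pH 10.5), 0 °C
Reagents that add atoms: potassium peroxymonosulfate (active part of Oxone), [K+].[O-]S(=O)(=O)OO
Why: Shi epoxidation, in which the chiral dioxirane reacts only with the electron-rich trisubstituted olefin through a spiro transition state and should set the (1R,10R) epoxide by reagent control; the vinyl, isopropenyl (allylic ester) and acrylate olefins are far less reactive.

Step 17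
Reactants: 22 the seco-diene epoxide of step 16
Product: 23 (1R,3S,4Z,6R,7R,8R,10R)-3-(benzoyloxy)-8-{[(2S,3R)-2,3-dimethyloxirane-2-carbonyl]oxy}-1,10-epoxygermacra-4,11(13)-dien-12,6-olide (CNP0324463.4)
Conditions: second-generation Hoveyda–Grubbs catalyst (H2IMes)Cl2Ru=CH(C6H4-2-OiPr) (20 mol %, in portions), 1,4-benzoquinone (cat.), toluene (1 mM), 100 °C, argon sparge
Reagents that add atoms: none
Why: The ruthenium alkylidene loads onto the monosubstituted C6 vinyl group, adds intramolecularly across the 1,1-disubstituted isopropenyl olefin at C4 to a ruthenacyclobutane, and cycloreversion releases ethylene and forms C4=C5 (Chauvin mechanism). The closest known reaction type is ring-closing olefin metathesis to trisubstituted medium-ring cycloalkenes, including ten-membered carbocycles that carry an α-methylene-γ-butyrolactone. The ten-membered ring C1–C10 is closed by olefin formation between two terminal alkenes, the new double bond lying inside the ring, and no other ring is touched. No stereocentre is created; the olefin geometry is set by the ring, since the trans-fused lactone (C6–C7) and the trans epoxide (C1–C10) already fix four ring atoms, so the E-trisubstituted olefin is the more strained closure and reversible metathesis at 100 °C should settle on the Z olefin (C3 and C6 cis). The step needs cyclisation over oligomerisation, for which high dilution, ethylene removal and the two rigid elements that fold the chain are relied on. It also needs chemoselectivity: the C11=C13 methylene is an electron-poor 1,1-disubstituted olefin, and the C1=C10 olefin, which could otherwise close a cyclohexene with the vinyl group, is already an epoxide.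

Compound list
1 | (S)-5-(hydroxymethyl)dihydrofuran-2(3H)-one | O=C1CC[C@@H](CO)O1 | starting material
2 | (S)-5-oxotetrahydrofuran-2-carbaldehyde | O=C1CC[C@@H](C=O)O1 | intermediate
3 | (S)-5-ethenyldihydrofuran-2(3H)-one | O=C1CC[C@@H](C=C)O1 | intermediate
4 | (5S)-5-ethenyl-3-(phenylselanyl)dihydrofuran-2(3H)-one | O=C1C([Se]c2ccccc2)C[C@@H](C=C)O1 | intermediate
5 | (5S)-5-ethenyl-3-(hydroxymethyl)-3-(phenylselanyl)dihydrofuran-2(3H)-one | O=C1C(CO)([Se]c2ccccc2)C[C@@H](C=C)O1 | intermediate (not isolated)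
6 | (R)-5-ethenyl-3-(hydroxymethyl)furan-2(5H)-one | O=C1C(CO)=C[C@@H](C=C)O1 | intermediate
7 | (R)-3-(bromomethyl)-5-ethenylfuran-2(5H)-one | O=C1C(CBr)=C[C@@H](C=C)O1 | intermediate
8 | tert-butyl(but-3-yn-1-yloxy)dimethylsilane | C#CCCO[Si](C)(C)C(C)(C)C | starting material
9 | (E)-{4-[(tert-butyldimethylsilyl)oxy]-2-methylbut-1-en-1-yl}dimethylalane | C[Al](C)/C=C(\C)CCO[Si](C)(C)C(C)(C)C | intermediate (not isolated)
10 | (E)-6-[(tert-butyldimethylsilyl)oxy]-4-methylhex-3-en-1-ol | OCC/C=C(\C)CCO[Si](C)(C)C(C)(C)C | intermediate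
11 | (E)-6-[(tert-butyldimethylsilyl)oxy]-4-methylhex-3-enal | O=CC/C=C(\C)CCO[Si](C)(C)C(C)(C)C | intermediate
12 | (3S,5E)-8-[(tert-butyldimethylsilyl)oxy]-2,6-dimethylocta-1,5-dien-3-ol | C=C(C)[C@@H](O)C/C=C(\C)CCO[Si](C)(C)C(C)(C)C | intermediate
13 | (3S,5E)-8-[(tert-butyldimethylsilyl)oxy]-2,6-dimethylocta-1,5-dien-3-yl benzoate | C=C(C)[C@@H](OC(=O)c1ccccc1)C/C=C(\C)CCO[Si](C)(C)C(C)(C)C | intermediate
14 | (3S,5E)-8-hydroxy-2,6-dimethylocta-1,5-dien-3-yl benzoate | C=C(C)[C@@H](OC(=O)c1ccccc1)C/C=C(\C)CCO | intermediate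
15 | (3S,5E)-2,6-dimethyl-8-oxoocta-1,5-dien-3-yl benzoate | C=C(C)[C@@H](OC(=O)c1ccccc1)C/C=C(\C)CC=O | intermediate
16 | (E)-2-methylbut-2-en-1-ol | C/C=C(\C)CO | starting material
17 | [(2R,3R)-2,3-dimethyloxiran-2-yl]methanol | OC[C@@]1(C)O[C@@H]1C | intermediate
18 | (2S,3R)-2,3-dimethyloxirane-2-carboxylic acid | OC(=O)[C@@]1(C)O[C@@H]1C | intermediate
19 | {[(5R)-5-ethenyl-2-oxo-2,5-dihydrofuran-3-yl]methyl}chromium dichloride | O=C1C(C[Cr](Cl)Cl)=C[C@@H](C=C)O1 | intermediate (not isolated)
20 | (3S,5E,8S)-8-[(2R,3R)-2-ethenyl-4-methylidene-5-oxooxolan-3-yl]-8-hydroxy-2,6-dimethylocta-1,5-dien-3-yl benzoate | C=C1C(=O)O[C@H](C=C)[C@H]1[C@@H](O)C/C(C)=C/C[C@H](OC(=O)c2ccccc2)C(C)=C | intermediate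
21 | (3S,5E,8R)-8-{[(2S,3R)-2,3-dimethyloxirane-2-carbonyl]oxy}-8-[(2R,3R)-2-ethenyl-4-methylidene-5-oxooxolan-3-yl]-2,6-dimethylocta-1,5-dien-3-yl benzoate | C=C1C(=O)O[C@H](C=C)[C@H]1[C@H](OC(=O)[C@@]2(C)O[C@@H]2C)C/C(C)=C/C[C@H](OC(=O)c2ccccc2)C(C)=C | intermediate
22 | (1R,10R)-epoxide of 21 (seco-diene; 3S,6R,7R,8R in germacranolide numbering) | C=C1C(=O)O[C@H](C=C)[C@H]1[C@H](OC(=O)[C@@]2(C)O[C@@H]2C)C[C@@]2(C)O[C@@H]2C[C@H](OC(=O)c2ccccc2)C(C)=C | intermediate
23 | (1R,3S,4Z,6R,7R,8R,10R)-3-(benzoyloxy)-8-{[(2S,3R)-2,3-dimethyloxirane-2-carbonyl]oxy}-1,10-epoxygermacra-4,11(13)-dien-12,6-olide (CNP0324463.4) | C=C1C(=O)O[C@@H]2/C=C(/C)[C@@H](OC(=O)c3ccccc3)C[C@H]3O[C@]3(C)C[C@@H](OC(=O)[C@@]3(C)O[C@@H]3C)[C@@H]12 | target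

Total step count: 17. Longest linear sequence: 10 steps (8 to 23; steps 6–11 and 14–17).

Steps most likely to fail

Step 17. Intermolecular metathesis through the vinyl groups may outrun closure of the strained ring, or the ruthenacycle may collapse to the E ring olefin. The fallback closes the same ring at C3–C4 instead, by an intramolecular Nozaki–Hiyama–Kishi reaction of a Z-alkenyl iodide with a C3 aldehyde, so that the olefin geometry is fixed before cyclisation and the carbocycle is still the last ring made. It sets out from 2 and 10 and comes back at 23.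
- Lactone half: aldehyde 2 would be olefinated (Stork–Zhao type) with the ylide from (1-iodoethyl)triphenylphosphonium iodide and NaN(SiMe3)2 to (S)-5-[(Z)-2-iodoprop-1-en-1-yl]dihydrofuran-2(3H)-one F1. The conditions of steps 3 to 5 would then give (5S)-5-[(Z)-2-iodoprop-1-en-1-yl]-3-(phenylselanyl)dihydrofuran-2(3H)-one F2, (S)-3-(hydroxymethyl)-5-[(Z)-2-iodoprop-1-en-1-yl]furan-2(5H)-one F3 and (S)-3-(bromomethyl)-5-[(Z)-2-iodoprop-1-en-1-yl]furan-2(5H)-one F4. The amide base is kept at −78 °C to avoid loss of HI.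
- Chain half: alcohol 10 would be silylated (t-BuPh2SiCl, imidazole) to (E)-1-[(tert-butyldimethylsilyl)oxy]-6-[(tert-butyldiphenylsilyl)oxy]-3-methylhex-3-ene F5. The smaller silyl group would be removed (PPTS, EtOH) to (E)-6-[(tert-butyldiphenylsilyl)oxy]-3-methylhex-3-en-1-ol F6, and buffered Dess–Martin oxidation would give (E)-6-[(tert-butyldiphenylsilyl)oxy]-3-methylhex-3-enal F7.
- Union and ring closure: CrCl2 without nickel, which leaves the alkenyl iodide alone, would join F4 and F7 to the trans lactone 8S alcohol with the iodopropenyl group on C6 F8. Mitsunobu esterification with 18 would give the 8R epoxy ester F9, and Shi epoxidation its (1R,10R)-epoxide F10. Bu4NF buffered with AcOH would free the C3 primary alcohol F11, and Dess–Martin oxidation would give the β,γ-epoxy aldehyde F12, used at once. CrCl2 with NiCl2 (cat.) in DMSO/THF at high dilution should close the carbocycle to the macrocyclic C3 carbinol F13.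
- Both C3 epimers of F13 lead to 23: the 3S alcohol with BzCl and pyridine (retention), the 3R alcohol by Mitsunobu reaction with benzoic acid (inversion).

Step 15. The C8 oxyphosphonium ion may lose a proton from C7 or C9 (both homoallylic) instead of being displaced by the α-branched carboxylate. The fallback makes the 8R carbinol directly, so that no inversion is needed. It sets out from 7 and comes back at 21.
- Bromide 7 would be converted with Bu3SnSnBu3 and Pd2(dba)3 (cat.) into (R)-5-ethenyl-3-[(tributylstannyl)methyl]furan-2(5H)-one F14.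
- BF3·OEt2 at −78 °C would add F14 to aldehyde 15 through an open antiperiplanar transition state, which is syn-selective and again anti to the C6 vinyl group, giving the 8R epimer of alcohol 20 F15.
- Yamaguchi esterification of F15 with 18 (2,4,6-trichlorobenzoyl chloride, Et3N, DMAP; retention) gives 21.

Step 8. Enantio-induction may be poor with this unbranched, isomerisation-prone aldehyde, or the double bond may move into conjugation before the addition. The fallback moves the asymmetric event to a ketone reduction. It sets out from 11 and comes back at 12.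
- Isopropenylmagnesium bromide would add to 11 to give racemic (5E)-8-[(tert-butyldimethylsilyl)oxy]-2,6-dimethylocta-1,5-dien-3-ol F16.
- Dess–Martin oxidation would give (E)-8-[(tert-butyldimethylsilyl)oxy]-2,6-dimethylocta-1,5-dien-3-one F17.
- Corey–Bakshi–Shibata reduction with the (R)-methyl oxazaborolidine and BH3·SMe2 (isopropenyl as the large group) should give the 3S alcohol 12.

Further compounds
F1 | step 17 | (S)-5-[(Z)-2-iodoprop-1-en-1-yl]dihydrofuran-2(3H)-one | O=C1CC[C@@H](/C=C(/C)I)O1
F2 | step 17 | (5S)-5-[(Z)-2-iodoprop-1-en-1-yl]-3-(phenylselanyl)dihydrofuran-2(3H)-one | O=C1C([Se]c2ccccc2)C[C@@H](/C=C(/C)I)O1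
F3 | step 17 | (S)-3-(hydroxymethyl)-5-[(Z)-2-iodoprop-1-en-1-yl]furan-2(5H)-one | O=C1C(CO)=C[C@@H](/C=C(/C)I)O1
F4 | step 17 | (S)-3-(bromomethyl)-5-[(Z)-2-iodoprop-1-en-1-yl]furan-2(5H)-one | O=C1C(CBr)=C[C@@H](/C=C(/C)I)O1
F5 | step 17 | (E)-1-[(tert-butyldimethylsilyl)oxy]-6-[(tert-butyldiphenylsilyl)oxy]-3-methylhex-3-ene | CC(C)(C)[Si](OCC/C=C(\C)CCO[Si](C)(C)C(C)(C)C)(c1ccccc1)c1ccccc1
F6 | step 17 | (E)-6-[(tert-butyldiphenylsilyl)oxy]-3-methylhex-3-en-1-ol | CC(C)(C)[Si](OCC/C=C(\C)CCO)(c1ccccc1)c1ccccc1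
F7 | step 17 | (E)-6-[(tert-butyldiphenylsilyl)oxy]-3-methylhex-3-enal | CC(C)(C)[Si](OCC/C=C(\C)CC=O)(c1ccccc1)c1ccccc1
F8 | step 17 | trans lactone 8S alcohol with the (Z)-2-iodoprop-1-enyl group on C6 and the silyl ether on C3 | C=C1C(=O)O[C@H](/C=C(/C)I)[C@H]1[C@@H](O)C/C(C)=C/CCO[Si](c1ccccc1)(c1ccccc1)C(C)(C)C
F9 | step 17 | 8R (2S,3R)-2,3-dimethyloxirane-2-carboxylate of F8 (inverted at C8) | C=C1C(=O)O[C@H](/C=C(/C)I)[C@H]1[C@H](OC(=O)[C@@]2(C)O[C@@H]2C)C/C(C)=C/CCO[Si](c1ccccc1)(c1ccccc1)C(C)(C)C
F10 | step 17 | (1R,10R)-epoxide of F9 | C=C1C(=O)O[C@H](/C=C(/C)I)[C@H]1[C@H](OC(=O)[C@@]2(C)O[C@@H]2C)C[C@@]2(C)O[C@@H]2CCO[Si](c1ccccc1)(c1ccccc1)C(C)(C)C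
F11 | step 17 | C3 primary alcohol from F10 | C=C1C(=O)O[C@H](/C=C(/C)I)[C@H]1[C@H](OC(=O)[C@@]2(C)O[C@@H]2C)C[C@@]2(C)O[C@@H]2CCO
F12 | step 17 | C3 aldehyde (β,γ-epoxy aldehyde) from F11 | C=C1C(=O)O[C@H](/C=C(/C)I)[C@H]1[C@H](OC(=O)[C@@]2(C)O[C@@H]2C)C[C@@]2(C)O[C@@H]2CC=O
F13 | step 17 | 3-debenzoyl 23 (macrocyclic C3 carbinol, both C3 epimers) | C=C1C(=O)O[C@@H]2/C=C(/C)C(O)C[C@H]3O[C@]3(C)C[C@@H](OC(=O)[C@@]3(C)O[C@@H]3C)[C@@H]12
F14 | step 15 | (R)-5-ethenyl-3-[(tributylstannyl)methyl]furan-2(5H)-one | O=C1C(C[Sn](CCCC)(CCCC)CCCC)=C[C@@H](C=C)O1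
F15 | step 15 | (3S,5E,8R)-8-[(2R,3R)-2-ethenyl-4-methylidene-5-oxooxolan-3-yl]-8-hydroxy-2,6-dimethylocta-1,5-dien-3-yl benzoate | C=C1C(=O)O[C@H](C=C)[C@H]1[C@H](O)C/C(C)=C/C[C@H](OC(=O)c2ccccc2)C(C)=C
F16 | step 8 | racemic (5E)-8-[(tert-butyldimethylsilyl)oxy]-2,6-dimethylocta-1,5-dien-3-ol | C=C(C)C(O)C/C=C(\C)CCO[Si](C)(C)C(C)(C)C
F17 | step 8 | (E)-8-[(tert-butyldimethylsilyl)oxy]-2,6-dimethylocta-1,5-dien-3-one | C=C(C)C(=O)C/C=C(\C)CCO[Si](C)(C)C(C)(C)C
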